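The ratio of one gain in target to the gain in the span before, over nearly equal spans, tells how much work a flask still has in it. Call this the tail ratio f. If later spans shrink by the same f, the gains form a geometric series, and what is still to come after a last gain g, following an earlier gain G, is g·g/(G − g).

Note for the bench: alder holds the ash charge and is to be read at 28 h.

| flask | substrate | reagent | free catalyst | time |
|---|---|---|---|---|
| ash | 250 mM | 375 mM | 5.00 mM |  |
| elm | 250 mM | 1100 mM | 5.00 mM |  |
| birch | 250 mM | 375 mM | 2.50 mM |  |
| oak | 380 mM | 375 mM | 5.00 mM |  |
| alder | 250 mM | 375 mM | 5.00 mM | 28 h |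

- ash run (time / h: [target] / mM): 1.6: 65.0; 3.2: 93.6; 4.8: 109.0; 6.3: 114.7; 7.9: 120.5; 9.5: 123.5
- elm run (time / h: [target] / mM): 1.6: 141.6; 3.2: 172.1; 4.8: 177.3; 6.3: 177.0; 7.9: 176.6; 9.5: 177.3
- birch run (time / h: [target] / mM): 1.6: 34.0; 3.2: 54.1; 4.8: 64.2; 6.3: 71.9; 7.9: 77.5; 9.5: 80.8
- oak run (time / h: [target] / mM): 1.6: 71.7; 3.2: 102.5; 4.8: 119.6; 6.3: 130.1; 7.9: 134.4; 9.5: 138.2

(readings scatter by 0.8 mM)

- the exponent of [reagent] in the starting rate at the charge of the ash run (at the point where two percent of the substrate have become target)
- the exponent of [substrate] in the starting rate at the charge of the ash run (at the point where two percent of the substrate have become target) (one fixed amount of target, the same in the runs compared)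
- target in the alder run at 28 h, as a share of the substrate charged

- Overall: substrate + reagent -> target, with free catalyst as catalyst.
- Constant volume, constant temperature.
- A reading of a species includes what of it is bound.
- An order is taken over about fifteen percent of the charge, up and down.

The ash run is the guide to alder, and its last spans, of 3.10 h and 3.20 h, give this reading:

G = 21.1 mM, g = 8.80 mM

f = g/G = 0.417

expected end = 123.5 mM + g·g/(G − g) = 130 mM, or 51.9% of the substrate charged

From the last ash reading to 28 h, f shrinks the remaining gain to a fraction 0.00637, so hardly any of it should remain unmade. This reckoning borrows the tail of the ash run, whose charge alder shares. The charge and the temperature of alder are not to be touched.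

The forecast gives 1.1 for the reagent exponent, 0.27 for the substrate exponent and 52% for alder, with “increments shrinking about 0.6-fold per 1.6 h”. That tail is the same ash tail, so the matching share is no check.

The flask gives 0.91, 0.33 and 50.8%.

    free catalyst + substrate ⇌ catalyst-substrate complex, settled at all times (6.950 /M)
    catalyst-substrate complex + reagent ⇌ ternary complex, settled at all times (0.6540 /M)
    ternary complex → target + free catalyst (90.36 /h)
    free catalyst + substrate → spent catalyst + substrate (1.818 /M/h)
    2 substrate → homo dimer (1.440 /M/h)

In alder at the start, the ternary complex gave target at 60.9 mM/h while substrate went to homo dimer at 180 mM/h, faster than target formed. By 28 h, at most 11.8 mM of substrate stood in alder beside 127 mM of target. That end lies 3.52 mM above the last ash reading, where f = 0.417 had given 6.50 mM. In elm, the first three readings give f = 0.170 and an end of 178 mM, and the elm reading at 9.5 h stands at 177.3 mM.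

All runs were generated by integration with constants of no real substance; scatter was added.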